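## Structural features

Atoms are numbered along the ring of the SMILES: C1 (CH–O–angeloyl), C2, C3, C4 (quaternary, bearing CH3 and C4'H2–O–tigloyl), C5, C6, C7 (CH–CH3), C8, C9 (C=O), C10 and C11 (quaternary, CH3). The core is the longipinane skeleton, tricyclo[5.4.0.0^{2,8}]undecane: a cyclobutane (C5, C6, C11, C10) whose corners C6 and C10 are spanned by C7–C8–C9 to give a bicyclo[3.1.1]heptan-2-one, and whose other corners C5 and C11 are tied by C4–C3–C2–C1 into a seven-membered ring. Of the seven stereocentres, four are contiguous on the cyclobutane (C5, C6, C10, C11), quaternary C11 carries the carbinol C1 and C5 carries quaternary C4; the C1 oxygen and C4' are cis on the seven-membered ring (both on the C10 side), and the C7 methyl lies on the face of the C5 bridge, away from the C11 methyl. Fragile points are the Z-configured angelate (it isomerises to the tiglate with base, nucleophiles or heat), both conjugated esters towards hydrides and organometallics, and the strained pinane-type cyclobutane next to any cationic centre; the bridgehead C10–H cannot be enolised, so the C9 ketone can only be manipulated through C8. The real difficulty is the four-membered ring with its quaternary corner C11 flanked by two further congested centres (C1 and, across C5, C4): a [2+2] cycloaddition is no shortcut, because all four cyclobutane carbons lie on the eleven-membered perimeter of the skeleton. The key step exploits two features: C11 (quaternary carbon) and C1 (carbinol) are neighbours, which is the retron of a trisubstituted oxirane, and C6 stands 1,3 to C10 in the six-membered ring C5–C6–C7–C8–C9–C10. An enolate carbon at C6 of a cis-fused bicyclo[5.4.0]undecane can therefore open a C11–C1 oxirane at its tertiary end in a 4-exo fashion, closing the cyclobutane, creating C11 and C6 and releasing the C1 hydroxyl in one operation.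

## Logic of the disconnections

24 is cut at the two acyl–oxygen bonds (at the C1 oxygen and at the C4' oxygen) to give 19, 20 and 22, passing through 21; 19 comes from 18 by loss of the silyl group. The conjugated esters tolerate neither hydrides nor organometallics, so they go on last, which removes ten carbons and both alkene geometries. The forward steps must distinguish the primary from the neopentyl secondary hydroxyl and must bring in the Z-ester at the very end without isomerisation.

18 is cut at the C7–CH3 bond to give 17. Methyl is to sit on the face of the C5 bridge, which is the open face of the enone because the C11 methyl overhangs the other one. A conjugate methyl delivery therefore sets C7 correctly, whereas adding hydrogen to a C7-methyl enone from the open face would be expected to give the epimer. The stereocentre is removed; the demand is clean 1,4-addition from the unshielded face.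

17 is traced back to 15 without cutting a skeletal bond: the C9 ketone and the C7=C8 double bond are exchanged for a C7 ketone and a C8=C9 methyl enol ether. The reason is that only a carbonyl at C7 makes C6 an enolisable carbon. The demand is a clean 1,2-reduction and hydrolysis with allylic transposition.

15 is cut at the C6–C11 bond of the cyclobutane to give 13, through 14. This removes the four-membered ring, the quaternary centre C11 and the C6 stereocentre, and turns the free C1 hydroxyl into an oxirane oxygen. The tricycle is reduced to a cis-fused bicycle with three stereocentres plus the oxirane. The demand is a kinetic enolate at C6 that attacks the tertiary oxirane carbon with inversion in a 4-exo mode.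

13 is cut at the two oxirane C–O bonds to 12, and 12 at the C11–CH3 bond, through 11 and 10, to 9. The C11 ketone of 9 is what activated the dienophile one step earlier, so it is the natural precursor of the methyl-bearing alkene. The demands are epoxidation on the face of H10, anti to the six-membered ring, and enolisation of the ketone towards C1 while C7 and C9 are still masked.

9 is cut at C5–C6 and C9–C10 to 7 and 8. One cycloaddition builds the six-membered ring, fixes the cis ring fusion and delivers C7 and C9 in different oxidation patterns. The bicycle is reduced to a monocycle with a single stereocentre. The demand is addition of the diene to the face of 7 that is anti to the silyloxymethyl group.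

7 is cut at C10, which is excised (bonds C10–C11 and C10–C5) to give 5 and then 4, through 6. A one-carbon ring expansion of a regiodefined silyl enol ether places the enone so that C4 is its gamma-quaternary carbon. The demand is that the enol double bond of 4 points towards the quaternary carbon.

4 is cut at the C4–CH3 bond to 2, and 2 at the O–Si bond to 1. An asymmetric conjugate addition creates the only stereocentre that is set by a catalyst, and the enolate it leaves is exactly the regioisomer needed for the ring expansion. The demand is high enantioselectivity at a quaternary carbon; every later stereocentre is derived from this one.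

## Other disconnections considered

Alternative 1: the disconnection that comes to mind first is the enone–alkene [2+2] photocycloaddition, cutting C5–C10 and C6–C11 together. Because both π-bonds must lie on the perimeter of the skeleton, the precursor has to be the eleven-membered dienone A1, and the forward key step would be a transannular photocycloaddition. A stereodefined cycloundecadienone costs more steps than the tricycle saves. A transannular closure would also be expected to begin with five-membered ring formation between C6 and C10, which leads to the straight bicyclo[3.2.0] adduct and not to the crossed bicyclo[3.1.1] one. The chosen plan forms one cyclobutane bond on a rigid bicycle in a polar step whose regiochemistry is fixed by geometry.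

Alternative 2: the same C6–C11 bond can be cut in a radical sense, with C6 as a ketone carbon. The precursor would be the cis-fused epoxy enone A2, and Cp2TiCl (trivalent titanium) would open the oxirane to the tertiary C11 radical, which adds 4-exo to the C6 carbonyl to give cyclobutanol A3. The radical closure is well matched to a carvone-type 2-methylcyclohexenone ring, but it leaves a tertiary hydroxyl on bridgehead C6 that the target lacks. Its removal by radical deoxygenation at a cyclobutane bridgehead, an allylic oxidation at C9 and a reduction at C7 from the hindered face add at least three uncertain steps. The chosen plan puts the carbonyl at C7, so C6 is the nucleophile, no extra oxygen is introduced, and the carbonyl is relayed to C9 by a transposition.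

Alternative 3: an intramolecular ketene–alkene [2+2] cycloaddition of a vinylketene, generated from a farnesane-type dienoyl chloride, would close the six- and four-membered rings together and give cyclobutanone A4, setting C11 stereospecifically from an E-alkene. The cut is C5–C10 and C6–C11, followed later by C4–C5. The weakness lies after the key step: the carbonyl ends up on C5, which must become a CH bonded to quaternary C4. This calls for C–C bond formation at a non-enolisable strained ketone and a tertiary deoxygenation, with the C4 configuration left to two nearly equivalent bridgehead environments. The chosen plan sets C4 first by catalysis and lets it control C5.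

Key step: step 9

Assumption: 1 and 8 are taken as catalogue compounds (1 is otherwise made in two steps from 3-ethoxycyclohex-2-en-1-one and 8 in one step from 4,4-dimethoxybut-3-en-2-one), and the sense of induction in step 2 is chosen through the enantiomer of the ligand.

## Route

Step 1
Reactants: 1 3-(hydroxymethyl)cyclohex-2-en-1-one
Product: 2 3-{[(tert-butyldiphenylsilyl)oxy]methyl}cyclohex-2-en-1-one
Conditions: t-BuPh2SiCl, imidazole, CH2Cl2, 0 °C to rt
Reagents that add atoms: tert-butyl(chloro)diphenylsilane, CC(C)(C)[Si](Cl)(c1ccccc1)c1ccccc1
Why: Silyl ether formation at a primary allylic alcohol; the bulky, acid- and base-stable silyl group later marks one face at the C4 stereocentre.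

Step 2
Reactants: 2 3-{[(tert-butyldiphenylsilyl)oxy]methyl}cyclohex-2-en-1-one
Product: 4 tert-butyl({(1S)-1-methyl-3-[(trimethylsilyl)oxy]cyclohex-2-en-1-yl}methoxy)diphenylsilane, via aluminium enolate 3 (not isolated)
Conditions: Me3Al, Cu(O2C-2-thienyl) (5 mol %), chiral phosphoramidite ligand (10 mol %, enantiomer giving the S centre), Et2O, −30 °C; then Me3SiOTf, −30 °C to rt
Reagents that add atoms: trimethylaluminium, C[Al](C)C; trimethylsilyl trifluoromethanesulfonate, C[Si](C)(C)OS(=O)(=O)C(F)(F)F
Why: Copper-catalysed asymmetric conjugate addition of a trialkylaluminium to a β-substituted cyclohexenone creates the quaternary stereocentre C4 under ligand control; silylation of the aluminium enolate fixes the enol double bond on the side of the quaternary carbon.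

Step 3
Reactants: 4 tert-butyl({(1S)-1-methyl-3-[(trimethylsilyl)oxy]cyclohex-2-en-1-yl}methoxy)diphenylsilane
Product: 5 (5S)-5-{[(tert-butyldiphenylsilyl)oxy]methyl}-5-methyl-1-[(trimethylsilyl)oxy]bicyclo[4.1.0]heptane
Conditions: Et2Zn, CH2I2, CH2Cl2, 0 °C to rt
Reagents that add atoms: diiodomethane, ICI
Why: Simmons–Smith cyclopropanation (Furukawa variant) of an electron-rich silyl enol ether; attack is drawn on the methyl face, but the facial outcome is without consequence because both cyclopropane stereocentres are destroyed in step 4.

Step 4
Reactants: 5 (5S)-5-{[(tert-butyldiphenylsilyl)oxy]methyl}-5-methyl-1-[(trimethylsilyl)oxy]bicyclo[4.1.0]heptane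
Product: 7 (4S)-4-{[(tert-butyldiphenylsilyl)oxy]methyl}-4-methylcyclohept-2-en-1-one, via β-chloro ketone 6 (not isolated)
Conditions: FeCl3, DMF, 0 °C to rt; then NaOAc, MeOH, reflux
Reagents that add atoms: none
Why: Oxidative ring expansion of a siloxycyclopropane (Ito–Saegusa type): one-electron oxidation cleaves the internal cyclopropane bond to the ring-enlarged β-chloro ketone, and dehydrochlorination gives the cycloheptenone; because the enol ether was regiodefined, the inserted carbon C10 lies between C11 and C5 and C4 becomes the gamma-quaternary centre.

Step 5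
Reactants: 7 (4S)-4-{[(tert-butyldiphenylsilyl)oxy]methyl}-4-methylcyclohept-2-en-1-one; 8 1,1-dimethoxy-3-[(trimethylsilyl)oxy]buta-1,3-diene
Product: 9 cis-fused cycloadduct (C11 ketone; C9 dimethyl ketal; C7=C8 trimethylsilyl enol ether)
Conditions: 8 (3 equiv), toluene, 130 °C, sealed tube
Reagents that add atoms: none
Why: Thermal Diels–Alder reaction of an enone with a 1,1-dialkoxy-3-silyloxy diene; the nucleophilic CH2 terminus (C6) bonds to the β-carbon C5 and the ketene acetal terminus (C9) to C10, suprafacial addition to the ring alkene gives the cis fusion at C5 and C10, and the diene should approach C5 anti to the larger silyloxymethyl substituent of the adjacent quaternary carbon (Felkin-type staggering), which places C6 cis to the C4 methyl.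

Step 6
Reactants: 9 cis-fused cycloadduct (C11 ketone; C9 dimethyl ketal; C7=C8 trimethylsilyl enol ether)
Product: 10 enol triflate of 9 (C11(OTf)=C1)
Conditions: KN(SiMe3)2, THF, −78 °C; then PhNTf2, −78 to 0 °C
Reagents that add atoms: N-phenylbis(trifluoromethanesulfonimide), O=S(=O)(N(c1ccccc1)S(=O)(=O)C(F)(F)F)C(F)(F)F
Why: Kinetic enolisation and O-triflation; the base removes a proton from the open C1 methylene and not the tertiary C10–H next to the ketal carbon, and the step is run while C7 and C9 are still masked because C10–H would become doubly activated once the vinylogous ester is unveiled.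

Step 7
Reactants: 10 enol triflate of 9 (C11(OTf)=C1)
Product: 12 cis-fused vinylogous ester (C7 ketone; C9 methoxy; C11-methyl C11=C1 alkene), via methylated silyl enol ether ketal 11 (not isolated)
Conditions: Me2CuLi (from MeLi, CuI), Et2O, −30 to 0 °C; then CF3CO2H, CH2Cl2, 0 °C
Reagents that add atoms: lithium dimethylcuprate, [Li+].C[Cu-]C
Why: Cuprate cross-coupling of an enol triflate installs the C11 methyl without moving the C11=C1 double bond; acid then cleaves the silyl enol ether and eliminates methanol from the β-keto ketal to give the 3-methoxy enone with its carbonyl at C7.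

Step 8
Reactants: 12 cis-fused vinylogous ester (C7 ketone; C9 methoxy; C11-methyl C11=C1 alkene)
Product: 13 C11–C1 oxirane of 12 (oxygen on the face of H10)
Conditions: mCPBA, NaHCO3, CH2Cl2, 0 °C
Reagents that add atoms: 3-chloroperoxybenzoic acid, OOC(=O)c1cccc(Cl)c1
Why: Prilezhaev epoxidation of the only isolated electron-rich alkene (the push-pull C8=C9 bond is deactivated); the peracid should approach from the face of H10, anti to the allylic C9 and the six-membered ring, which gives the oxirane whose C11–O bond is anti to C6 and whose oxygen is cis to the silyloxymethyl group.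

Step 9
Reactants: 13 C11–C1 oxirane of 12 (oxygen on the face of H10)
Product: 15 tricyclic vinylogous ester (cyclobutane closed; free C1 hydroxyl), via lithium enolate 14 (not isolated)
Conditions: LiN(i-Pr)2, THF, −78 °C; then BF3·OEt2, −78 to −40 °C; aq. NH4Cl
Reagents that add atoms: none
Why: The amide base removes a C6 proton kinetically (α'-deprotonation of a 3-alkoxy enone, as in Stork–Danheiser alkylations) to give the cross-conjugated enolate 14, in which C6 lies 1,3 to C10 and directly beneath the pseudo-axial C11; after Lewis acid activation of the oxirane, C6 opens it at the tertiary carbon C11 with inversion, forming the C6–C11 bond. This single 4-exo-tet closure makes the cyclobutane (C5, C6, C11, C10) and with it the bicyclo[3.1.1]heptenone and the complete tricycle. The closest known reaction type is the intramolecular opening of oxiranes by tethered nitrile- or ketone-stabilised carbanions to give cyclobutanes (epoxynitrile and epoxy ketone cyclisations), which favours the exo four-membered over the endo five-membered mode, also at the more substituted oxirane carbon. C11 is set by backside attack, so its configuration follows from the oxirane of step 8; C6 can only bond on the face on which the cis ring fusion holds C11; C1 keeps its C–O bond and emerges as the alcohol with the configuration of the target. The step needs α' over gamma (C10–H) deprotonation, which kinetic conditions at −78 °C should secure (a gamma-enolate would eliminate the oxirane). It needs attack at C11 over C1, which the exo geometry and the greater cationic character of the tertiary carbon under BF3 should secure. It needs C- over O-alkylation, which is secured because O-alkylation would create a bridgehead enol ether excluded by Bredt's rule.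

Step 10
Reactants: 15 tricyclic vinylogous ester (cyclobutane closed; free C1 hydroxyl)
Product: 17 tricyclic enone (C9 ketone; C7=C8), via allylic alcohol 16 (not isolated)
Conditions: i-Bu2AlH, CH2Cl2, −78 °C; then 1 M HCl, THF, 0 °C to rt
Reagents that add atoms: water, O
Why: Stork–Danheiser transposition: 1,2-reduction of the vinylogous ester carbonyl at C7 and acid hydrolysis of the resulting allylic enol ether move the carbonyl to C9 and the double bond to C7=C8; the free C1 hydroxyl only consumes one equivalent of hydride.

Step 11
Reactants: 17 tricyclic enone (C9 ketone; C7=C8)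
Product: 18 6-{[(tert-butyldiphenylsilyl)oxy]methyl}-3-hydroxy-2,6,9-trimethyltricyclo[5.4.0.0^{2,8}]undecan-11-one
Conditions: Me2CuLi (from MeLi, CuI), Et2O, −40 to 0 °C; aq. NH4Cl
Reagents that add atoms: lithium dimethylcuprate, [Li+].C[Cu-]C
Why: Conjugate addition of a Gilman cuprate to a bicyclo[3.1.1]heptenone; methyl is delivered to C7 from the face of the C5–H bridge, anti to the C11 methyl that overhangs the other face, which gives the C7 configuration of the target.

Step 12
Reactants: 18 6-{[(tert-butyldiphenylsilyl)oxy]methyl}-3-hydroxy-2,6,9-trimethyltricyclo[5.4.0.0^{2,8}]undecan-11-one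
Product: 19 3-hydroxy-6-(hydroxymethyl)-2,6,9-trimethyltricyclo[5.4.0.0^{2,8}]undecan-11-one
Conditions: Bu4NF, AcOH, THF, rt
Reagents that add atoms: none
Why: Fluoride-mediated cleavage of the silyl ether, buffered with acetic acid so that the ketone is not exposed to basic fluoride.

Step 13
Reactants: 19 3-hydroxy-6-(hydroxymethyl)-2,6,9-trimethyltricyclo[5.4.0.0^{2,8}]undecan-11-one; 20 (E)-2-methylbut-2-enoyl chloride (tigloyl chloride)
Product: 21 [3-hydroxy-2,6,9-trimethyl-11-oxotricyclo[5.4.0.0^{2,8}]undecan-6-yl]methyl (E)-2-methylbut-2-enoate
Conditions: 20, pyridine, CH2Cl2, −30 °C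
Reagents that add atoms: none
Why: Chemoselective acylation with an acid chloride: the primary hydroxyl reacts, whereas the secondary C1 hydroxyl next to quaternary C11 is far slower; the E geometry of the tiglate is the stable one.

Step 14
Reactants: 21 [3-hydroxy-2,6,9-trimethyl-11-oxotricyclo[5.4.0.0^{2,8}]undecan-6-yl]methyl (E)-2-methylbut-2-enoate; 22 (Z)-2-methylbut-2-enoic acid (angelic acid)
Product: 24 CNP0276938.2 (target), via mixed anhydride 23 (not isolated)
Conditions: 22, 2,4,6-trichlorobenzoyl chloride, Et3N, toluene, rt; then 21, toluene, 80 °C
Reagents that add atoms: none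
Why: Yamaguchi-type esterification through the 2,4,6-trichlorobenzoyl mixed anhydride, a method suited to hindered alcohols and to angelic acid because no nucleophilic base is present that could isomerise the Z double bond; the step is last so that the Z-ester meets no further reagent.

## Compound list

1 | 3-(hydroxymethyl)cyclohex-2-en-1-one | O=C1C=C(CO)CCC1 | starting material
2 | 3-{[(tert-butyldiphenylsilyl)oxy]methyl}cyclohex-2-en-1-one | O=C1C=C(CO[Si](c2ccccc2)(c2ccccc2)C(C)(C)C)CCC1 | intermediate
3 | dimethylaluminium enolate of (3S)-3-{[(tert-butyldiphenylsilyl)oxy]methyl}-3-methylcyclohexan-1-one, enol double bond towards the quaternary carbon (not isolated) | C[Al](C)OC1=C[C@@](C)(CO[Si](c2ccccc2)(c2ccccc2)C(C)(C)C)CCC1 | intermediate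
4 | tert-butyl({(1S)-1-methyl-3-[(trimethylsilyl)oxy]cyclohex-2-en-1-yl}methoxy)diphenylsilane | C[Si](C)(C)OC1=C[C@@](C)(CO[Si](c2ccccc2)(c2ccccc2)C(C)(C)C)CCC1 | intermediate
5 | (5S)-5-{[(tert-butyldiphenylsilyl)oxy]methyl}-5-methyl-1-[(trimethylsilyl)oxy]bicyclo[4.1.0]heptane, cyclopropane cis-fused on the face of the methyl group | C[Si](C)(C)O[C@@]12C[C@@H]1[C@@](C)(CO[Si](c3ccccc3)(c3ccccc3)C(C)(C)C)CCC2 | intermediate
6 | 4-{[(tert-butyldiphenylsilyl)oxy]methyl}-3-chloro-4-methylcycloheptan-1-one, quaternary centre as in 4, either C3 epimer (not isolated) | O=C1CC(Cl)[C@@](C)(CO[Si](c2ccccc2)(c2ccccc2)C(C)(C)C)CCC1 | intermediate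
7 | (4S)-4-{[(tert-butyldiphenylsilyl)oxy]methyl}-4-methylcyclohept-2-en-1-one | O=C1C=C[C@@](C)(CO[Si](c2ccccc2)(c2ccccc2)C(C)(C)C)CCC1 | intermediate
8 | 1,1-dimethoxy-3-[(trimethylsilyl)oxy]buta-1,3-diene | C=C(O[Si](C)(C)C)C=C(OC)OC | starting material
9 | 4a,9a-cis-5-{[(tert-butyldiphenylsilyl)oxy]methyl}-1,1-dimethoxy-5-methyl-3-[(trimethylsilyl)oxy]-1,4,4a,5,6,7,8,9a-octahydro-9H-benzo[7]annulen-9-one, 5-methyl cis to the C4 methylene | COC1(OC)C=C(O[Si](C)(C)C)C[C@H]2[C@@H]1C(=O)CCC[C@]2(C)CO[Si](c3ccccc3)(c3ccccc3)C(C)(C)C | intermediate
10 | 4a,9a-cis-5-{[(tert-butyldiphenylsilyl)oxy]methyl}-1,1-dimethoxy-5-methyl-3-[(trimethylsilyl)oxy]-4,4a,5,6,7,9a-hexahydro-1H-benzo[7]annulen-9-yl trifluoromethanesulfonate | COC1(OC)C=C(O[Si](C)(C)C)C[C@H]2[C@@H]1C(OS(=O)(=O)C(F)(F)F)=CCC[C@]2(C)CO[Si](c3ccccc3)(c3ccccc3)C(C)(C)C | intermediate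
11 | 9-methyl analogue of 10 (methyl in place of the triflate; not isolated) | COC1(OC)C=C(O[Si](C)(C)C)C[C@H]2[C@@H]1C(C)=CCC[C@]2(C)CO[Si](c3ccccc3)(c3ccccc3)C(C)(C)C | intermediate
12 | 4a,9a-cis-5-{[(tert-butyldiphenylsilyl)oxy]methyl}-1-methoxy-5,9-dimethyl-4,4a,5,6,7,9a-hexahydro-3H-benzo[7]annulen-3-one | COC1=CC(=O)C[C@H]2[C@@H]1C(C)=CCC[C@]2(C)CO[Si](c3ccccc3)(c3ccccc3)C(C)(C)C | intermediate
13 | 8,9-epoxide of 12 (C11–C1 oxirane in target numbering), oxygen on the face of H-9a and cis to the silyloxymethyl group | COC1=CC(=O)C[C@H]2[C@@H]1[C@]3(C)O[C@@H]3CC[C@]2(C)CO[Si](c4ccccc4)(c4ccccc4)C(C)(C)C | intermediate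
14 | lithium α'-enolate of 13 (C6=C7–O–Li; not isolated) | [Li+].COC1=CC([O-])=C[C@H]2[C@@H]1[C@]3(C)O[C@@H]3CC[C@]2(C)CO[Si](c4ccccc4)(c4ccccc4)C(C)(C)C | intermediate
15 | 6-{[(tert-butyldiphenylsilyl)oxy]methyl}-3-hydroxy-11-methoxy-2,6-dimethyltricyclo[5.4.0.0^{2,8}]undec-10-en-9-one, configuration of the target at all ring centres | O[C@@H]1CC[C@](C)(CO[Si](c4ccccc4)(c4ccccc4)C(C)(C)C)[C@H]2[C@@H]3C(=O)C=C(OC)[C@H]2[C@@]31C | intermediate
16 | 9-hydroxy analogue of 15 (allylic alcohol, either C9 epimer; not isolated) | O[C@@H]1CC[C@](C)(CO[Si](c4ccccc4)(c4ccccc4)C(C)(C)C)[C@H]2[C@@H]3C(O)C=C(OC)[C@H]2[C@@]31C | intermediate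
17 | 6-{[(tert-butyldiphenylsilyl)oxy]methyl}-3-hydroxy-2,6-dimethyltricyclo[5.4.0.0^{2,8}]undec-9-en-11-one | O[C@@H]1CC[C@](C)(CO[Si](c4ccccc4)(c4ccccc4)C(C)(C)C)[C@H]2[C@@H]3C=CC(=O)[C@H]2[C@@]31C | intermediate
18 | 6-{[(tert-butyldiphenylsilyl)oxy]methyl}-3-hydroxy-2,6,9-trimethyltricyclo[5.4.0.0^{2,8}]undecan-11-one | O[C@@H]1CC[C@](C)(CO[Si](c4ccccc4)(c4ccccc4)C(C)(C)C)[C@H]2[C@@H]3[C@H](C)CC(=O)[C@H]2[C@@]31C | intermediate
19 | 3-hydroxy-6-(hydroxymethyl)-2,6,9-trimethyltricyclo[5.4.0.0^{2,8}]undecan-11-one | O[C@@H]1CC[C@](C)(CO)[C@H]2[C@@H]3[C@H](C)CC(=O)[C@H]2[C@@]31C | intermediate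
20 | (E)-2-methylbut-2-enoyl chloride (tigloyl chloride) | C/C=C(\C)C(=O)Cl | starting material
21 | [3-hydroxy-2,6,9-trimethyl-11-oxotricyclo[5.4.0.0^{2,8}]undecan-6-yl]methyl (E)-2-methylbut-2-enoate | O[C@@H]1CC[C@](C)(COC(=O)/C(C)=C/C)[C@H]2[C@@H]3[C@H](C)CC(=O)[C@H]2[C@@]31C | intermediate
22 | (Z)-2-methylbut-2-enoic acid (angelic acid) | C/C=C(/C)C(=O)O | starting material
23 | (Z)-2-methylbut-2-enoic 2,4,6-trichlorobenzoic anhydride (not isolated) | C/C=C(/C)C(=O)OC(=O)c1c(Cl)cc(Cl)cc1Cl | intermediate
24 | CNP0276938.2: [3-{[(Z)-2-methylbut-2-enoyl]oxy}-2,6,9-trimethyl-11-oxotricyclo[5.4.0.0^{2,8}]undecan-6-yl]methyl (E)-2-methylbut-2-enoate | C/C=C(/C)C(=O)O[C@@H]1CC[C@](C)(COC(=O)/C(C)=C/C)[C@H]2[C@@H]3[C@H](C)CC(=O)[C@H]2[C@@]31C | target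

## Step count and least certain steps

Total: 14 steps. Longest linear sequence: 14 steps, from 1 to 24; 8, 20 and 22 are used as purchased.

**Step 9 (key step).** Three processes can divert it. The enolate may open the oxirane at the secondary carbon C1, closing a five-membered ring. The Lewis acid may trigger a hydride shift in the oxirane before the C–C bond forms. The kinetic α'-enolate may equilibrate to the gamma-dienolate, which eliminates the oxirane. The fallback changes from the anionic to a cationic manifold and sets out from 13. Enolisation with LiN(i-Pr)2 and trapping with Me3SiCl gives the isolable 2-silyloxy diene F1. F1 is then exposed to TiCl4 at −78 °C, so that the oxirane ionises at its tertiary carbon and is captured by C6 in a Mukaiyama-type alkylation of a silyl enol ether. Work-up returns to the route at 15.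

**Step 5.** The cycloaddition may be slow, because the β-carbon C5 is neopentylic, and the diene may discriminate poorly between the methyl and the silyloxymethyl face of 7. The fallback sets out from 7 and 8 and abandons the concerted reaction for a stepwise ionic annulation. Catalytic Me3SiOTf in CH2Cl2 at −78 °C should effect a Mukaiyama–Michael addition of the CH2 terminus of 8 to C5, followed by a second Michael closure of the new C10 silyl enol ether onto the β,β-dimethoxy enone carbon C9. The open transition state of the first bond formation is governed by the same anti preference. The sequence comes back to the route at 9 and makes no compound outside the route (F0).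

**Step 8.** The peracid may attack the face of the six-membered ring. That would give the diastereomeric oxirane, in which C6 cannot reach the backside of the C11–O bond and C1 would end up epimeric. The fallback sets out from 12 and replaces steric control by delivery from a hydroxyl group. Bu4NF removes the silyl group to give the hydroxymethyl compound F2. Its hydroxyl sits on the required face and directs VO(acac)2/t-BuOOH, or a hydrogen-bonded peracid, to give the epoxy alcohol F3. Re-silylation with t-BuPh2SiCl and imidazole comes back to the route at 13.

**Step 14.** Acylation of the neopentyl secondary alcohol may be sluggish, and Z to E isomerisation of the angelate may occur during activation or heating. The fallback sets out from 21 and builds the Z double bond on the molecule. Esterification with 2-[bis(2,2,2-trifluoroethoxy)phosphoryl]propanoic acid (carbodiimide, 4-dimethylaminopyridine) gives the phosphonate ester F4. A Still–Gennari olefination of F4 with acetaldehyde (KN(SiMe3)2, 18-crown-6, THF, −78 °C) should then give the Z-2-methylbut-2-enoate. It comes back to the route at 24.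

## Further compounds

F1 | step 9 | trimethylsilyl dienol ether of 13 (C6=C7–OSiMe3) | COC1=CC(O[Si](C)(C)C)=C[C@H]2[C@@H]1[C@]3(C)O[C@@H]3CC[C@]2(C)CO[Si](c4ccccc4)(c4ccccc4)C(C)(C)C
F0 | step 5 | none | none
F2 | step 8 | 4a,9a-cis-5-(hydroxymethyl)-1-methoxy-5,9-dimethyl-4,4a,5,6,7,9a-hexahydro-3H-benzo[7]annulen-3-one | COC1=CC(=O)C[C@H]2[C@@H]1C(C)=CCC[C@]2(C)CO
F3 | step 8 | 8,9-epoxide of F2, oxygen cis to the hydroxymethyl group | COC1=CC(=O)C[C@H]2[C@@H]1[C@]3(C)O[C@@H]3CC[C@]2(C)CO
F4 | step 14 | 2-[bis(2,2,2-trifluoroethoxy)phosphoryl]propanoate of 21 at the C1 oxygen (either configuration at the phosphonate-bearing carbon) | CC(C(=O)O[C@@H]1CC[C@](C)(COC(=O)/C(C)=C/C)[C@H]2[C@@H]3[C@H](C)CC(=O)[C@H]2[C@@]31C)P(=O)(OCC(F)(F)F)OCC(F)(F)F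
A1 | alternative 1 | (2E,8E)-4-hydroxy-7-(hydroxymethyl)-3,7,10-trimethylcycloundeca-2,8-dien-1-one, centres as in the target | O[C@@H]1CC[C@](C)(CO)/C=C/[C@H](C)CC(=O)/C=C/1C
A2 | alternative 2 | cis-fused bicyclic epoxy enone (C6 ketone, C7-methyl C7=C8 alkene, C11–C1 oxirane, C4 bearing methyl and hydroxymethyl) | O=C1C(C)=CC[C@@H]2[C@H]1[C@@](C)(CO)CC[C@H]3O[C@@]23C
A3 | alternative 2 | tricyclic cyclobutanol with a tertiary hydroxyl on bridgehead C6 (C7-methyl C7=C8 alkene, C1 hydroxyl, C4 hydroxymethyl) | O[C@@H]1CC[C@](C)(CO)[C@H]2[C@]3(O)C(C)=CC[C@H]2[C@@]31C
A4 | alternative 3 | 2,6-dimethyl-6-(4-methylpent-3-en-1-yl)bicyclo[3.1.1]hept-2-en-7-one | O=C1[C@@H]2C(C)=CC[C@H]1[C@]2(C)CCC=C(C)C
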